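## Retrosynthetic overview

1. Two monoterpenes supply all twenty carbons: geranyl acetate gives C1–C8 with both branch methyls, and (R)-linalool gives C9–C18 with the C11 carbinol centre already set. They are joined at C8–C9 by an alkyl–alkyl Suzuki coupling.
2. C7 comes from a hydroxyl-directed asymmetric hydrogenation of the 6,7-olefin, after allylic oxidation of the C8 methyl.
3. C2 and the 3(20)-methylidene come from Sharpless epoxidation of the 2E-allylic alcohol followed by Ti-mediated epoxide-to-allylic-alcohol isomerisation, then acetylation.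
4. Rings: there is only one, the tetrasubstituted oxane. It is closed in the last step by proton-initiated Markovnikov addition of the C11 tertiary hydroxyl to the C14=C15 olefin, the hydroxy-olefin cyclisation presumed for the biosynthesis.

Assumption: phytane numbering is used (C1 = CH2OAc, C2 = CHOAc, C3 = methylidene carbon, C7 = CHMe, C11 and C15 = the carbons bonded to the ring oxygen); in this numbering the target is (2R,7R,11S).

## Route

Step 1
Reactants: 1 geranyl acetate, (2E)-3,7-dimethylocta-2,6-dien-1-yl acetate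
Product: 2 (2E,6E)-8-hydroxy-3,7-dimethylocta-2,6-dien-1-yl acetate
Conditions: SeO2 (10 mol %), t-BuOOH (2.5 equiv), salicylic acid (10 mol %), CH2Cl2, rt
Reagents that add atoms: tert-butyl hydroperoxide, CC(C)(C)OO (source of the new oxygen, relayed by catalytic selenium dioxide, O=[Se]=O)
Why: Sharpless–Umbreit SeO2-catalysed allylic oxidation (ene reaction then [2,3]-sigmatropic shift) hydroxylates only the E-methyl (C8) of the electron-rich 6,7-olefin, because the 2,3-olefin is deactivated by the allylic acetate; no stereocentre is formed.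

Step 2
Reactants: 2 (2E,6E)-8-hydroxy-3,7-dimethylocta-2,6-dien-1-yl acetate
Product: 3 (2E,7R)-8-hydroxy-3,7-dimethyloct-2-en-1-yl acetate
Conditions: H2 (100 atm), Ru(OAc)2[(R)-BINAP] (1 mol %), MeOH, 20 °C
Reagents that add atoms: none
Why: Noyori hydroxyl-directed asymmetric hydrogenation reduces only the 6,7-olefin, which carries the free allylic OH, and the (R)-BINAP complex is predicted to add H2 to the same olefin face as in geraniol → (S)-citronellol, which sets C7 as R.

Step 3
Reactants: 3 (2E,7R)-8-hydroxy-3,7-dimethyloct-2-en-1-yl acetate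
Product: 4 (2E,7R)-8-bromo-3,7-dimethyloct-2-en-1-yl acetate
Conditions: CBr4, PPh3, CH2Cl2, 0 °C
Reagents that add atoms: carbon tetrabromide, BrC(Br)(Br)Br
Why: Appel reaction converts the primary alcohol into the bromide under neutral conditions that leave the allylic acetate and the C7 centre untouched.

Step 4
Reactants: 5 (R)-(−)-linalool, (3R)-3,7-dimethylocta-1,6-dien-3-ol; 4 (2E,7R)-8-bromo-3,7-dimethyloct-2-en-1-yl acetate
Product: 8 (2E,7R,11S)-3,7,11,15-tetramethylhexadeca-2,14-diene-1,11-diol, via B-alkyl-9-BBN adduct 6 (not isolated), via C20 hydroxy acetate 7 (not isolated)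
Conditions: 5 (1.6 equiv), 9-BBN, THF, 0 °C → rt; then 4, NiCl2·glyme (6 mol %), trans-N,N′-dimethylcyclohexane-1,2-diamine (8 mol %), KOt-Bu, i-BuOH, dioxane, rt; then K2CO3, MeOH, rt
Reagents that add atoms: none
Why: 9-BBN hydroborates only the monosubstituted vinyl group (boron on C9), and the B-alkyl-9-BBN then couples with the β-branched primary bromide in a Fu nickel-catalysed alkyl–alkyl Suzuki–Miyaura reaction, while the alkoxide medium and methanolysis remove the acetate; C7 and C11 are carried through unchanged (C11 becomes S only by a change in CIP priorities).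

Step 5
Reactants: 8 (2E,7R,11S)-3,7,11,15-tetramethylhexadeca-2,14-diene-1,11-diol
Product: 10 (2R,7R,11S)-7,11,15-trimethyl-3-methylidenehexadec-14-ene-1,2,11-triol, via epoxy alcohol 9 (not isolated)
Conditions: Ti(OiPr)4 (20 mol %), L-(+)-diethyl tartrate (24 mol %), t-BuOOH (1.5 equiv), 4 Å MS, CH2Cl2, −20 °C; then P(OMe)3; then Ti(OiPr)4 (2.5 equiv), rt; aqueous tartaric acid work-up
Reagents that add atoms: tert-butyl hydroperoxide, CC(C)(C)OO
Why: Sharpless asymmetric epoxidation with the L-tartrate gives the (2S,3S)-epoxide under reagent control, and the Morgans–Sharpless Ti-mediated epoxy alcohol rearrangement then removes a proton from the C3 methyl (cis to the Ti-bound CH2O) and opens C3–O, so the C2–O bond keeps its configuration and becomes 2R.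

Step 6
Reactants: 10 (2R,7R,11S)-7,11,15-trimethyl-3-methylidenehexadec-14-ene-1,2,11-triol
Product: 11 (2R,7R,11S)-11-hydroxy-7,11,15-trimethyl-3-methylidenehexadec-14-ene-1,2-diyl diacetate
Conditions: Ac2O (2.5 equiv), pyridine, CH2Cl2, 0 °C → rt
Reagents that add atoms: acetic anhydride, CC(=O)OC(C)=O
Why: Standard O-acetylation takes the primary and the secondary allylic hydroxyl, while the hindered tertiary C11 hydroxyl does not react under these conditions.

Step 7
Reactants: 11 (2R,7R,11S)-11-hydroxy-7,11,15-trimethyl-3-methylidenehexadec-14-ene-1,2-diyl diacetate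
Product: 12 (2R,7R)-7-methyl-3-methylidene-10-[(2S)-2,6,6-trimethyloxan-2-yl]decane-1,2-diyl diacetate (target)
Conditions: Bi(OTf)3 (2 mol %), CH2Cl2, 0 °C; then Et3N
Reagents that add atoms: none
Why: Biomimetic acid-catalysed intramolecular Markovnikov hydroalkoxylation (cycloetherification): only the electron-rich 14,15-olefin is protonated (the 3(20)-olefin is deactivated by two acetoxy groups) and the C15 cation is trapped by the C11 hydroxyl in a six-membered closure, so the C11–O bond is never broken and the linalool-derived centre is retained as 11S.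

## Compound list

1 | geranyl acetate, (2E)-3,7-dimethylocta-2,6-dien-1-yl acetate | CC(=O)OC/C=C(\C)CCC=C(C)C | starting material
2 | (2E,6E)-8-hydroxy-3,7-dimethylocta-2,6-dien-1-yl acetate | CC(=O)OC/C=C(\C)CC/C=C(\C)CO | intermediate
3 | (2E,7R)-8-hydroxy-3,7-dimethyloct-2-en-1-yl acetate | CC(=O)OC/C=C(\C)CCC[C@@H](C)CO | intermediate
4 | (2E,7R)-8-bromo-3,7-dimethyloct-2-en-1-yl acetate | CC(=O)OC/C=C(\C)CCC[C@@H](C)CBr | intermediate
5 | (R)-(−)-linalool, (3R)-3,7-dimethylocta-1,6-dien-3-ol | C=C[C@](C)(O)CCC=C(C)C | starting material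
6 | (3S)-1-(9-borabicyclo[3.3.1]nonan-9-yl)-3,7-dimethyloct-6-en-3-ol | CC(C)=CCC[C@@](C)(O)CCB1C2CCCC1CCC2 | intermediate
7 | (2E,7R,11S)-11-hydroxy-3,7,11,15-tetramethylhexadeca-2,14-dien-1-yl acetate | CC(=O)OC/C=C(\C)CCC[C@@H](C)CCC[C@](C)(O)CCC=C(C)C | intermediate
8 | (2E,7R,11S)-3,7,11,15-tetramethylhexadeca-2,14-diene-1,11-diol | OC/C=C(\C)CCC[C@@H](C)CCC[C@](C)(O)CCC=C(C)C | intermediate
9 | (2S,3S,7S,11S)-2,3-epoxy-3,7,11,15-tetramethylhexadec-14-ene-1,11-diol (C7 reads S here only through CIP priorities; the centre is unchanged) | OC[C@@H]1O[C@@]1(C)CCC[C@@H](C)CCC[C@](C)(O)CCC=C(C)C | intermediate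
10 | (2R,7R,11S)-7,11,15-trimethyl-3-methylidenehexadec-14-ene-1,2,11-triol | C=C(CCC[C@@H](C)CCC[C@](C)(O)CCC=C(C)C)[C@H](CO)O | intermediate
11 | (2R,7R,11S)-11-hydroxy-7,11,15-trimethyl-3-methylidenehexadec-14-ene-1,2-diyl diacetate | C=C(CCC[C@@H](C)CCC[C@](C)(O)CCC=C(C)C)[C@H](COC(C)=O)OC(C)=O | intermediate
12 | (2R,7R)-7-methyl-3-methylidene-10-[(2S)-2,6,6-trimethyloxan-2-yl]decane-1,2-diyl diacetate | C=C(CCC[C@@H](C)CCC[C@@]1(C)CCCC(C)(C)O1)[C@H](COC(C)=O)OC(C)=O | target

## Step count and risk

Total step count: 7. Longest linear sequence: 7 steps (1 → 12); (R)-linalool 5 enters unmodified in step 4.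

Most likely to fail, first: step 4. The alkyl–alkyl Suzuki coupling has to join a β-branched primary bromide to a borane that carries a free tertiary hydroxyl. The fallback reverses the polarity of the two partners; it sets out from 5 (through 6) and 4 and comes back at 7. Iodinolysis of 6 (I2, NaOMe) gives (3R)-1-iodo-3,7-dimethyloct-6-en-3-ol F3. Zinc insertion into 4 (Zn dust, LiCl, THF) gives bromo[(2R,6E)-8-acetoxy-2,6-dimethyloct-6-en-1-yl]zinc F4. A Knochel-type alkyl–alkyl Negishi coupling of F3 with F4 (Ni(acac)2, 4-fluorostyrene, Bu4NI, THF/NMP, −5 °C) then gives 7, which is methanolysed to 8 as in the step.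

Second: step 2. The sense and level of induction for an (E)-2-methyl-2-alken-1-ol under Ru–BINAP are argued by analogy with geraniol and must be checked on the first run. The fallback moves the reduction to the aldehyde oxidation level and to an enzyme; it sets out from 2 and comes back at 3. MnO2 oxidation of 2 gives the enal (2E,6E)-3,7-dimethyl-8-oxoocta-2,6-dien-1-yl acetate F1. An (R)-selective ene-reductase of the Old Yellow Enzyme family (NADPH recycled with glucose and glucose dehydrogenase) reduces the 6,7-olefin to (2E,7R)-3,7-dimethyl-8-oxooct-2-en-1-yl acetate F2. This epimerisable aldehyde is reduced at once with NaBH4 (MeOH, 0 °C) to 3.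

Third: step 7. The late acid step could protonate the 3(20)-olefin, ionise an allylic acetate, or reopen the oxane at C11–O and erode that centre. The fallback replaces protonation by an electrophile-triggered ring closure followed by reductive removal of the electrophile; it sets out from 11 and comes back at 12. Intramolecular alkoxymercuration of 11 (Hg(OAc)2, THF, 0 °C) gives the Markovnikov-closed organomercurial (2R,7R)-10-[(2S,5RS)-5-(acetoxymercurio)-2,6,6-trimethyloxan-2-yl]-7-methyl-3-methylidenedecane-1,2-diyl diacetate F5. Demercuration of F5 (NaBH4, DMF, 0 °C) gives 12.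

## Further compounds

F1 | step 2 | (2E,6E)-3,7-dimethyl-8-oxoocta-2,6-dien-1-yl acetate | CC(=O)OC/C=C(\C)CC/C=C(\C)C=O
F2 | step 2 | (2E,7R)-3,7-dimethyl-8-oxooct-2-en-1-yl acetate | CC(=O)OC/C=C(\C)CCC[C@@H](C)C=O
F3 | step 4 | (3R)-1-iodo-3,7-dimethyloct-6-en-3-ol | CC(C)=CCC[C@@](C)(O)CCI
F4 | step 4 | bromo[(2R,6E)-8-acetoxy-2,6-dimethyloct-6-en-1-yl]zinc | CC(=O)OC/C=C(\C)CCC[C@@H](C)C[Zn]Br
F5 | step 7 | (2R,7R)-10-[(2S,5RS)-5-(acetoxymercurio)-2,6,6-trimethyloxan-2-yl]-7-methyl-3-methylidenedecane-1,2-diyl diacetate | C=C(CCC[C@@H](C)CCC[C@@]1(C)CCC([Hg]OC(C)=O)C(C)(C)O1)[C@H](COC(C)=O)OC(C)=O
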